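**Retrosynthetic overview**
1. Target 18 ⇐ hydroxy butenolide 14 by C2 acetylation, desilylation, selective C13 acetylation and C8 methacrylation.
2. 14 ⇐ acyclic ynal 13 + CO: one macrocyclic hetero-Pauson–Khand [2+2+1] closes the ten-membered carbocycle (C6–C7) and the butenolide (C11–C12, C12–O) together and sets C6.
3. 13 ⇐ ynal 8 by two catalyst-controlled vinylogous Mukaiyama aldol reactions with the same dienolate 5 (C8, then C2, and both E-alkenes), each followed by DIBAL reduction to the next aldehyde.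
4. 8 ⇐ TBS propargyl ether + DMF; 5 ⇐ 3-methylbut-2-enoyl chloride + morpholine.
5. Ring order: no ring before step 9; both rings form in step 9.

Assumption: germacrane numbering is used in the text (lactone O on C6, C7=C11 butenolide alkene, C12 lactone C=O, C13 the CH2O carbon, OAc on C2, methacrylate on C8); the target is (2R,6R,8S),1(10)E,4E, which is (4S,8R,11aR) in cyclodeca[b]furan numbering.

**Step 1**
Reactants: 1 3-methylbut-2-enoyl chloride; 2 morpholine
Product: 3 3-methyl-1-(morpholin-4-yl)but-2-en-1-one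
Conditions: Et3N, CH2Cl2, 0 °C to rt
Reagents that add atoms: none
Why: Nucleophilic acyl substitution (amidation of an acid chloride) with no stereocentre involved.

**Step 2**
Reactants: 3 3-methyl-1-(morpholin-4-yl)but-2-en-1-one
Product: 5 (Z)-4-[1-(tert-butyldimethylsilyloxy)-3-methylbuta-1,3-dien-1-yl]morpholine, via potassium dienolate 4 (not isolated)
Conditions: KHMDS, THF, −78 °C; then TBSCl, −78 °C to rt; distil
Reagents that add atoms: tert-butyldimethylsilyl chloride, CC(C)(C)[Si](C)(C)Cl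
Why: γ-Deprotonation of the β,β-dimethyl enamide gives the extended dienolate, whose O-silylation gives the conjugated N,O-silyl ketene acetal used by Denmark for vinylogous aldol reactions.

**Step 3**
Reactants: 6 tert-butyldimethyl(prop-2-yn-1-yloxy)silane
Product: 8 4-(tert-butyldimethylsilyloxy)but-2-ynal, via lithium acetylide 7 (not isolated)
Conditions: n-BuLi, THF, −78 °C; DMF; inverse quench into aq. KH2PO4/MTBE, 0 °C
Reagents that add atoms: N,N-dimethylformamide, CN(C)C=O
Why: Acetylide formylation with DMF, where the buffered inverse quench releases the ynal without conjugate addition of dimethylamine.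

**Step 4**
Reactants: 8 4-(tert-butyldimethylsilyloxy)but-2-ynal; 5 (Z)-4-[1-(tert-butyldimethylsilyloxy)-3-methylbuta-1,3-dien-1-yl]morpholine
Product: 9 (2E,5S)-8-(tert-butyldimethylsilyloxy)-5-hydroxy-3-methyl-1-(morpholin-4-yl)oct-2-en-6-yn-1-one
Conditions: SiCl4 (1.1 equiv), (S,S)-Denmark bisphosphoramide (5 mol %), i-Pr2NEt (10 mol %), CH2Cl2, −78 °C; aq. NaHCO3
Reagents that add atoms: none
Why: Lewis-base-catalysed, SiCl4-mediated vinylogous Mukaiyama aldol reaction in which the dienolate attacks through its γ-carbon on the Si face of the activated ynal (the (R,R)-catalyst is taken as Re-selective, hence (S,S) here), setting C8 (S) and the E-trisubstituted C10=C1 alkene.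

**Step 5**
Reactants: 9 (2E,5S)-8-(tert-butyldimethylsilyloxy)-5-hydroxy-3-methyl-1-(morpholin-4-yl)oct-2-en-6-yn-1-one
Product: 10 (2E,5S)-5,8-bis(tert-butyldimethylsilyloxy)-3-methyl-1-(morpholin-4-yl)oct-2-en-6-yn-1-one
Conditions: TBSCl, imidazole, DMF, rt
Reagents that add atoms: tert-butyldimethylsilyl chloride, CC(C)(C)[Si](C)(C)Cl
Why: Standard silylation of a secondary propargylic alcohol, which turns the C8 oxygen into a group that does not ionise at the propargylic position in step 9.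

**Step 6**
Reactants: 10 (2E,5S)-5,8-bis(tert-butyldimethylsilyloxy)-3-methyl-1-(morpholin-4-yl)oct-2-en-6-yn-1-one
Product: 11 (2E,5S)-5,8-bis(tert-butyldimethylsilyloxy)-3-methyloct-2-en-6-ynal
Conditions: DIBAL-H (1.2 equiv), THF, −78 °C; Rochelle salt
Reagents that add atoms: none
Why: Partial reduction of a morpholine amide, which behaves like a Weinreb amide and holds at the tetrahedral aluminium hemiaminal until work-up, so the enal is obtained directly and C8 is untouched.

**Step 7**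
Reactants: 11 (2E,5S)-5,8-bis(tert-butyldimethylsilyloxy)-3-methyloct-2-en-6-ynal; 5 (Z)-4-[1-(tert-butyldimethylsilyloxy)-3-methylbuta-1,3-dien-1-yl]morpholine
Product: 12 (2E,5R,6E,9S)-9,12-bis(tert-butyldimethylsilyloxy)-5-hydroxy-3,7-dimethyl-1-(morpholin-4-yl)dodeca-2,6-dien-10-yn-1-one
Conditions: SiCl4 (1.1 equiv), (R,R)-Denmark bisphosphoramide (5 mol %), i-Pr2NEt (10 mol %), CH2Cl2, −78 °C; aq. NaHCO3
Reagents that add atoms: none
Why: Second vinylogous Mukaiyama aldol reaction, now with Re-face attack on the enal under control of the antipodal catalyst (the remote C8 centre has no influence), setting C2 (R) and the E-trisubstituted C4=C5 alkene.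

**Step 8**
Reactants: 12 (2E,5R,6E,9S)-9,12-bis(tert-butyldimethylsilyloxy)-5-hydroxy-3,7-dimethyl-1-(morpholin-4-yl)dodeca-2,6-dien-10-yn-1-one
Product: 13 (2E,5R,6E,9S)-9,12-bis(tert-butyldimethylsilyloxy)-5-hydroxy-3,7-dimethyldodeca-2,6-dien-10-ynal
Conditions: DIBAL-H (2.3 equiv), THF, −78 °C; Rochelle salt
Reagents that add atoms: none
Why: Partial amide reduction as in step 6, with the first equivalent of hydride consumed by the free C2 hydroxyl, giving the δ-hydroxy E-enal, which cannot close to a lactol.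

**Step 9**
Reactants: 13 (2E,5R,6E,9S)-9,12-bis(tert-butyldimethylsilyloxy)-5-hydroxy-3,7-dimethyldodeca-2,6-dien-10-ynal
Product: 14 (4S,6E,8R,10E,11aR)-4-(tert-butyldimethylsilyloxy)-3-[(tert-butyldimethylsilyloxy)methyl]-8-hydroxy-6,10-dimethyl-4,5,8,9-tetrahydrocyclodeca[b]furan-2(11aH)-one
Conditions: Mo(CO)6 (1.5 equiv), DMSO (10 equiv), PhMe, 100 °C, Ar, syringe-pump addition of 13 over 12 h (final 2 mM)
Reagents that add atoms: molybdenum hexacarbonyl, [Mo].[C-]#[O+].[C-]#[O+].[C-]#[O+].[C-]#[O+].[C-]#[O+].[C-]#[O+]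
Why: Proposed new method: macrocyclic hetero-Pauson–Khand [2+2+1], in which the Mo(CO)3(DMSO)3 fragment formed in situ binds the alkyne and the enal C=O, oxidative cyclisation gives an oxamolybdacyclopentene (C6–C7 bond, ten-membered ring, the other regiochemistry needing a bridged trans-cycloundecene), and CO insertion into Mo–C11 followed by C–O reductive elimination closes the butenolide, the closest known reactions being the Mo(CO)6/DMSO hetero-Pauson–Khand cyclisation of ynals to 5- and 6-ring-fused butenolides and Ni(0)-mediated macrocyclic ynal oxidative cyclisations, with the silyl ethers keeping both propargylic C–O bonds inert to Mo(0) and C6 (R) expected from 1,3-induction by C8 through a crown-like transition state with the C8 silyloxy group exo (6,8-cis oxygen pattern).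

**Step 10**
Reactants: 14 (4S,6E,8R,10E,11aR)-4-(tert-butyldimethylsilyloxy)-3-[(tert-butyldimethylsilyloxy)methyl]-8-hydroxy-6,10-dimethyl-4,5,8,9-tetrahydrocyclodeca[b]furan-2(11aH)-one
Product: 15 (4S,6E,8R,10E,11aR)-4-(tert-butyldimethylsilyloxy)-3-[(tert-butyldimethylsilyloxy)methyl]-6,10-dimethyl-2-oxo-2,4,5,8,9,11a-hexahydrocyclodeca[b]furan-8-yl acetate
Conditions: Ac2O, pyridine, DMAP (cat.), CH2Cl2, 0 °C
Reagents that add atoms: acetic anhydride, CC(=O)OC(C)=O
Why: DMAP-catalysed acetylation of the only free hydroxyl (C2), placed after ring closure so that no δ-acyloxy enal or allylic acetate is exposed to hot Mo(0).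

**Step 11**
Reactants: 15 (4S,6E,8R,10E,11aR)-4-(tert-butyldimethylsilyloxy)-3-[(tert-butyldimethylsilyloxy)methyl]-6,10-dimethyl-2-oxo-2,4,5,8,9,11a-hexahydrocyclodeca[b]furan-8-yl acetate
Product: 16 (4S,6E,8R,10E,11aR)-4-hydroxy-3-(hydroxymethyl)-6,10-dimethyl-2-oxo-2,4,5,8,9,11a-hexahydrocyclodeca[b]furan-8-yl acetate
Conditions: HF·pyridine, pyridine/THF, 0 °C to rt
Reagents that add atoms: none
Why: Buffered fluoride desilylation removes both TBS ethers while leaving the acetate, the lactone and the base-sensitive C6–H untouched.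

**Step 12**
Reactants: 16 (4S,6E,8R,10E,11aR)-4-hydroxy-3-(hydroxymethyl)-6,10-dimethyl-2-oxo-2,4,5,8,9,11a-hexahydrocyclodeca[b]furan-8-yl acetate
Product: 17 [(4S,6E,8R,10E,11aR)-8-acetoxy-4-hydroxy-6,10-dimethyl-2-oxo-2,4,5,8,9,11a-hexahydrocyclodeca[b]furan-3-yl]methyl acetate
Conditions: AcCl (1.05 equiv), 2,4,6-collidine, CH2Cl2, −78 °C
Reagents that add atoms: acetyl chloride, CC(=O)Cl
Why: Chemoselective acetylation of the primary allylic C13 alcohol over the hindered secondary C8 alcohol, which sits next to the tetrasubstituted alkene (acyl chloride/collidine protocol for primary-selective acylation).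

**Step 13**
Reactants: 17 [(4S,6E,8R,10E,11aR)-8-acetoxy-4-hydroxy-6,10-dimethyl-2-oxo-2,4,5,8,9,11a-hexahydrocyclodeca[b]furan-3-yl]methyl acetate
Product: 18 (4S,6E,8R,10E,11aR)-8-acetoxy-3-(acetoxymethyl)-6,10-dimethyl-2-oxo-2,4,5,8,9,11a-hexahydrocyclodeca[b]furan-4-yl 2-methylprop-2-enoate
Conditions: methacrylic anhydride, Et3N, DMAP, BHT (cat.), CH2Cl2, 0 °C to rt
Reagents that add atoms: methacrylic anhydride, C=C(C)C(=O)OC(=O)C(C)=C
Why: DMAP-catalysed acylation of the remaining C8 hydroxyl with retention at C8, where translactonisation is impossible because C8 is trans to the lactone carbonyl across C7=C11.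

**Compound list**
1 | 3-methylbut-2-enoyl chloride | CC(C)=CC(=O)Cl | starting material
2 | morpholine | C1COCCN1 | starting material
3 | 3-methyl-1-(morpholin-4-yl)but-2-en-1-one | CC(C)=CC(=O)N1CCOCC1 | intermediate
4 | potassium (Z)-3-methyl-1-(morpholin-4-yl)buta-1,3-dien-1-olate (not isolated) | C=C(C)/C=C(\[O-])N1CCOCC1.[K+] | intermediate
5 | (Z)-4-[1-(tert-butyldimethylsilyloxy)-3-methylbuta-1,3-dien-1-yl]morpholine | C=C(C)/C=C(\O[Si](C)(C)C(C)(C)C)N1CCOCC1 | intermediate
6 | tert-butyldimethyl(prop-2-yn-1-yloxy)silane | C#CCO[Si](C)(C)C(C)(C)C | starting material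
7 | [3-(tert-butyldimethylsilyloxy)prop-1-yn-1-yl]lithium (not isolated) | [Li]C#CCO[Si](C)(C)C(C)(C)C | intermediate
8 | 4-(tert-butyldimethylsilyloxy)but-2-ynal | O=CC#CCO[Si](C)(C)C(C)(C)C | intermediate
9 | (2E,5S)-8-(tert-butyldimethylsilyloxy)-5-hydroxy-3-methyl-1-(morpholin-4-yl)oct-2-en-6-yn-1-one | O=C(/C=C(\C)C[C@H](O)C#CCO[Si](C)(C)C(C)(C)C)N1CCOCC1 | intermediate
10 | (2E,5S)-5,8-bis(tert-butyldimethylsilyloxy)-3-methyl-1-(morpholin-4-yl)oct-2-en-6-yn-1-one | O=C(/C=C(\C)C[C@H](O[Si](C)(C)C(C)(C)C)C#CCO[Si](C)(C)C(C)(C)C)N1CCOCC1 | intermediate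
11 | (2E,5S)-5,8-bis(tert-butyldimethylsilyloxy)-3-methyloct-2-en-6-ynal | O=C/C=C(\C)C[C@H](O[Si](C)(C)C(C)(C)C)C#CCO[Si](C)(C)C(C)(C)C | intermediate
12 | (2E,5R,6E,9S)-9,12-bis(tert-butyldimethylsilyloxy)-5-hydroxy-3,7-dimethyl-1-(morpholin-4-yl)dodeca-2,6-dien-10-yn-1-one | O=C(/C=C(\C)C[C@@H](O)/C=C(\C)C[C@H](O[Si](C)(C)C(C)(C)C)C#CCO[Si](C)(C)C(C)(C)C)N1CCOCC1 | intermediate
13 | (2E,5R,6E,9S)-9,12-bis(tert-butyldimethylsilyloxy)-5-hydroxy-3,7-dimethyldodeca-2,6-dien-10-ynal | O=C/C=C(\C)C[C@@H](O)/C=C(\C)C[C@H](O[Si](C)(C)C(C)(C)C)C#CCO[Si](C)(C)C(C)(C)C | intermediate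
14 | (4S,6E,8R,10E,11aR)-4-(tert-butyldimethylsilyloxy)-3-[(tert-butyldimethylsilyloxy)methyl]-8-hydroxy-6,10-dimethyl-4,5,8,9-tetrahydrocyclodeca[b]furan-2(11aH)-one | CC(C)(C)[Si](C)(C)O[C@H]1C/C(C)=C/[C@H](O)C/C(C)=C/[C@H]2OC(=O)C(CO[Si](C)(C)C(C)(C)C)=C12 | intermediate
15 | (4S,6E,8R,10E,11aR)-4-(tert-butyldimethylsilyloxy)-3-[(tert-butyldimethylsilyloxy)methyl]-6,10-dimethyl-2-oxo-2,4,5,8,9,11a-hexahydrocyclodeca[b]furan-8-yl acetate | CC(C)(C)[Si](C)(C)O[C@H]1C/C(C)=C/[C@H](OC(C)=O)C/C(C)=C/[C@H]2OC(=O)C(CO[Si](C)(C)C(C)(C)C)=C12 | intermediate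
16 | (4S,6E,8R,10E,11aR)-4-hydroxy-3-(hydroxymethyl)-6,10-dimethyl-2-oxo-2,4,5,8,9,11a-hexahydrocyclodeca[b]furan-8-yl acetate | O[C@H]1C/C(C)=C/[C@H](OC(C)=O)C/C(C)=C/[C@H]2OC(=O)C(CO)=C12 | intermediate
17 | [(4S,6E,8R,10E,11aR)-8-acetoxy-4-hydroxy-6,10-dimethyl-2-oxo-2,4,5,8,9,11a-hexahydrocyclodeca[b]furan-3-yl]methyl acetate | O[C@H]1C/C(C)=C/[C@H](OC(C)=O)C/C(C)=C/[C@H]2OC(=O)C(COC(C)=O)=C12 | intermediate
18 | (4S,6E,8R,10E,11aR)-8-acetoxy-3-(acetoxymethyl)-6,10-dimethyl-2-oxo-2,4,5,8,9,11a-hexahydrocyclodeca[b]furan-4-yl 2-methylprop-2-enoate (CNP0309304.1) | C=C(C)C(=O)O[C@H]1C/C(C)=C/[C@H](OC(C)=O)C/C(C)=C/[C@H]2OC(=O)C(COC(C)=O)=C12 | target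

**Totals**
Total step count: 13. Longest linear sequence: 12 steps (1, 2, 4–13); the chain from 6 is 11 steps (3–13).

**Three steps most likely to fail**

Step 9 (ring closure to a ten-membered ring by a hetero-Pauson–Khand reaction is unprecedented; the enal may bind Mo through C=C; the C6 configuration is the least secure stereochemical element of the route). Fallback, from 13 back to 17, with the two rings made in two separate operations. Acetylation of 13 (Ac2O, pyridine) gives (2E,5R,6E,9S)-9,12-bis(tert-butyldimethylsilyloxy)-3,7-dimethyl-1-oxododeca-2,6-dien-10-yn-5-yl acetate F1. Selective cleavage of the primary silyl ether (HF·pyridine/pyridine, THF, 0 °C) gives the propargylic alcohol F2, and CBr4/PPh3 converts it into the propargylic bromide F3. Intramolecular Cr(II)-mediated SE2′ allenylation of the aldehyde (CrCl2, THF, high dilution) closes the ten-membered ring to the α-allenol F4; a Kishi-type chiral sulfonamide ligand can be added to impose the C6 configuration by reagent control. PdCl2-catalysed, CuCl2-mediated chlorocyclocarbonylation of this 2,3-allenol under CO builds the butenolide as the 13-chloride F5. CsOAc in DMF gives the 2,13-diacetate 8-silyl ether F6, and HF·pyridine returns 17, from which step 13 follows.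

Step 4 (ynals are outside the best-documented scope of this catalyst, so the ee, and with it C8, may be low). Fallback, from 8 and 5 back to 9, with C8 set by reduction instead of by C–C bond formation. The BF3·OEt2-promoted vinylogous Mukaiyama aldol reaction gives the racemic hydroxy amide F7. Dess–Martin oxidation (NaHCO3, CH2Cl2) gives the ynone F8. Midland reduction with (S)-Alpine-Borane (from (−)-α-pinene) then delivers 9 with C8 (S).

Step 8 (partial reduction of an enamide bearing a free alkoxide may stall or over-reduce; step 6 uses the same reaction on a simpler substrate). Fallback, from 12 back to 13, through the alcohol oxidation level. Exhaustive reduction of the amide with lithium amidotrihydroborate (LiNH2BH3, THF, 0 °C to rt) gives the allylic 1,5-diol F9. Oxidation of the primary allylic alcohol alone (TEMPO, PhI(OAc)2, CH2Cl2) then gives 13.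

**Further compounds**
F1 | step 9 | (2E,5R,6E,9S)-9,12-bis(tert-butyldimethylsilyloxy)-3,7-dimethyl-1-oxododeca-2,6-dien-10-yn-5-yl acetate | O=C/C=C(\C)C[C@@H](OC(C)=O)/C=C(\C)C[C@H](O[Si](C)(C)C(C)(C)C)C#CCO[Si](C)(C)C(C)(C)C
F2 | step 9 | (2E,5R,6E,9S)-9-(tert-butyldimethylsilyloxy)-12-hydroxy-3,7-dimethyl-1-oxododeca-2,6-dien-10-yn-5-yl acetate | O=C/C=C(\C)C[C@@H](OC(C)=O)/C=C(\C)C[C@H](O[Si](C)(C)C(C)(C)C)C#CCO
F3 | step 9 | (2E,5R,6E,9S)-12-bromo-9-(tert-butyldimethylsilyloxy)-3,7-dimethyl-1-oxododeca-2,6-dien-10-yn-5-yl acetate | O=C/C=C(\C)C[C@@H](OC(C)=O)/C=C(\C)C[C@H](O[Si](C)(C)C(C)(C)C)C#CCBr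
F4 | step 9 | (1R,2E,5R,6E,9S)-9-(tert-butyldimethylsilyloxy)-10-ethenylidene-1-hydroxy-3,7-dimethylcyclodeca-2,6-dien-5-yl acetate | CC(C)(C)[Si](C)(C)O[C@H]1C/C(C)=C/[C@H](OC(C)=O)C/C(C)=C/[C@@H](O)C1=C=C
F5 | step 9 | (4S,6E,8R,10E,11aR)-4-(tert-butyldimethylsilyloxy)-3-(chloromethyl)-6,10-dimethyl-2-oxo-2,4,5,8,9,11a-hexahydrocyclodeca[b]furan-8-yl acetate | CC(C)(C)[Si](C)(C)O[C@H]1C/C(C)=C/[C@H](OC(C)=O)C/C(C)=C/[C@H]2OC(=O)C(CCl)=C12
F6 | step 9 | [(4S,6E,8R,10E,11aR)-8-acetoxy-4-(tert-butyldimethylsilyloxy)-6,10-dimethyl-2-oxo-2,4,5,8,9,11a-hexahydrocyclodeca[b]furan-3-yl]methyl acetate | CC(C)(C)[Si](C)(C)O[C@H]1C/C(C)=C/[C@H](OC(C)=O)C/C(C)=C/[C@H]2OC(=O)C(COC(C)=O)=C12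
F7 | step 4 | racemic (2E)-8-(tert-butyldimethylsilyloxy)-5-hydroxy-3-methyl-1-(morpholin-4-yl)oct-2-en-6-yn-1-one | O=C(/C=C(\C)CC(O)C#CCO[Si](C)(C)C(C)(C)C)N1CCOCC1
F8 | step 4 | (2E)-8-(tert-butyldimethylsilyloxy)-3-methyl-1-(morpholin-4-yl)oct-2-en-6-yne-1,5-dione | O=C(/C=C(\C)CC(=O)C#CCO[Si](C)(C)C(C)(C)C)N1CCOCC1
F9 | step 8 | (2E,5R,6E,9S)-9,12-bis(tert-butyldimethylsilyloxy)-3,7-dimethyldodeca-2,6-dien-10-yne-1,5-diol | OC/C=C(\C)C[C@@H](O)/C=C(\C)C[C@H](O[Si](C)(C)C(C)(C)C)C#CCO[Si](C)(C)C(C)(C)C
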